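**The balance.** We start from a balance: as far as these two readings see, activated form plus ring counts what the activator has made, so we call that the visible sum. The dusk flask and the autumn run take their activator on one schedule.

| flask | substrate | activator | remark | time |
|---|---|---|---|---|
| dusk | 20 mM | 18 mM (in portions, 3) | the very flask that is asked about, followed so far; portions every 8.0 h |  |
| autumn | 13 mM | 18 mM (in portions, 3) | run made earlier; portions every 8.0 h |  |
| flask | 20 mM | 18.0 mM (in portions, 3) | the portions of activator follow each other after 8.0 h, the first at the start | 25 h |

| run | time / h | activated form / % | ring / % |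
|---|---|---|---|
| dusk | 0.667 | 4 | 3 |
| dusk | 1.33 | 5 | 1 |
| dusk | 2.00 | 5 | 2 |
| dusk | 3.00 | 10 | 0 |
| dusk | 4.00 | 10 | 4 |
| dusk | 5.00 | 12 | 3 |
| autumn | 4.00 | 13 | 5 |
| autumn | 8.00 | 19 | 6 |
| autumn | 10.0 | 25 | 12 |
| autumn | 15.0 | 31 | 15 |
| autumn | 20.0 | 37 | 25 |
| autumn | 25.0 | 29 | 32 |

(readings scatter by 2 percentage points)

1. amount of activated form in percent of the substrate charged, at 80 min, 6.0 h and 25 h

**Closing rate.** Ring gained, divided by the area under the activated-form curve, is the closing rate: the fraction of activated form that closes to ring per hour. In the autumn run, the area up to 15.0 h is 2.74 h of charge and the later area is 3.35 h. The two windows give 0.0547 h⁻¹ and 0.0507 h⁻¹, close for readings this scattered, so we take the whole run: 0.0525 h⁻¹.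

**The sum.** The autumn sum at 25 h reads as 44.1% of the activator spent. Taking activator loss as pseudo-first-order in substrate, we scale the unspent share by the ratio of substrate charges, which puts the dusk sum at 53.2%.

**Two ways.** One way copies the autumn split: activated form held 47.5% of the sum, giving 25.3% in the dusk flask. The other feeds the sum steadily and lets it close at the autumn closing rate, which leaves a share of 55.7%, or 29.6%. They part, with the steady share above the autumn one. The steady feed cheats: at 10.0 h the autumn sum already read 37.0% of the substrate charged, against 61.0% at the last reading, so the material is older and has closed further. We commit to 25.3% at 25 h. The dusk readings themselves give 5% at 80 min and, extended along their slope, 13.0% at 6.0 h.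

**The forecast.** It says 6.5%, 13.5% and 29%, above ours at the end, with “three portions give about 58% formed and about 27% ring”.

**The flask.** It gives 5.99%, 13.3% and 24.6%.

    substrate + activated form → open dimer (k = 2.60 M⁻¹ h⁻¹)
    activated form → ring (k = 0.0570 h⁻¹)
    substrate + activator → activated form (k = 9.40 M⁻¹ h⁻¹)
    activator + ring → over-reaction product (k = 0.390 M⁻¹ h⁻¹)

At 25 h, activated form goes to ring 4.6 times as fast as to open dimer. From 21.8% at 16.0 h to 24.6% at 25.0 h, the closing rate predicts 11 percentage points of new ring, and the flask's ring rose from 13.8% to 26.2%. On the autumn run's last interval the same rate gives 8.7 points, against 7 points read.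

The data were computed on assumed constants.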